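The numbers in the tables were computed from invented constants; noise was put on by code.

**Two constants.** Two constants carry this flask, and both rest on first-order constants read from the last substrate readings of the earlier runs: 0.00207 s⁻¹ in the south-east run and 0.00743 s⁻¹ in the east run.

| setting | south-east | east | flask |
|---|---|---|---|
| substrate | 0.050 M | 0.050 M | 0.050 M |
| acid | 0.025 mM | 0.10 mM | 0.0500 mM |
| remark | run made earlier | run made earlier |  |
| time |  |  | 3.0 min |

| run | time / s | substrate / % | target / % |
|---|---|---|---|
| south-east | 25.0 | 94 | 4 |
| south-east | 50.0 | 92 | 3 |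
| south-east | 80.0 | 80 | 15 |
| south-east | 120 | 78 | 18 |
| east | 10.0 | 90 | 8 |
| east | 20.0 | 84 | 14 |
| east | 50.0 | 70 | 29 |
| east | 120 | 41 | 52 |

(each reading ± 2 percentage points)

- part of the substrate that has reacted at 3.0 min
- pH of the solution at 3.0 min

- acid is the free proton; pH is minus the decimal logarithm of its molar concentration

**Order in acid.** The first guess is a rate constant proportional to [acid], but the ratio of the two constants, 3.59, is smaller than the ratio of the two charges of acid, 4.00. A straight line with an intercept therefore replaces it, though the gap lies near the scatter. Its slope is the catalytic constant, the rise of the first-order constant per unit of [acid], 71.5 M⁻¹ s⁻¹, and its intercept, the acid-free constant, is 2.84 × 10⁻⁴ s⁻¹.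

**Steady acid?** The line is worth little if [acid] falls during a run. The earlier east reading gives 0.00713 s⁻¹, close to the later constant. Within the scatter, then, the east run shows no fall in [acid], and its loss of substrate reads as pseudo-first-order.

**Own reckoning.** At the flask's [acid], the line gives a constant of 0.00386 s⁻¹, so the estimate for 3.0 min, taking [acid] to stay near its charge, is a loss of 50.1% of the substrate.

**Forecast.** The forecast gives 50% (44% to 57%) and pH 4.3 (4.25 to 4.42), holding that “The acid appears to act as a catalyst”.

**Result.** The flask gives 51.7% reacted and pH 4.30.

    weak acid ⇌ conjugate base + acid, settled at all times (K = 1.30 × 10⁻¹⁰ M)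
    weak acid → by-product carried off (k = 0.00792 s⁻¹)
    substrate + acid → weak acid + acid + target (k = 78.2 M⁻¹ s⁻¹)
    target → over-reaction product (k = 0.00346 s⁻¹)
    substrate → weak acid + target (k = 1.28 × 10⁻⁴ s⁻¹)

At 3.00 min, the flask's step through acid uses substrate 31 times as fast as the step without it, while acid stands at 100% of its charge beside 3.29 × 10⁻⁸ M of conjugate base. The line's 71.5 M⁻¹ s⁻¹ gave 50.1% here, and at 1.3 × 10⁻⁴ M of acid it gives 82.2%, where that neighbouring flask stands at 84.3%.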